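A percentage point of the E charged is the coin I count in, and the readings below are told in it.

| setting | birch | oak | flask |
|---|---|---|---|
| E | 0.25 M (fed, over 40 s) | 0.50 M (fed, over 40 s) | 0.25 M (fed, over 40 s) |
| J | 1.8 equiv | 1.8 equiv | 1.80 equiv |
| remark | the very flask that is asked about, followed so far; the fed solution adds 0.10 times the starting volume | run made earlier; the fed solution adds 0.10 times the starting volume | the fed solution adds 0.10 times the starting volume |
| time |  |  | 2.0 min |
| volume of the second phase over the first |  |  | 0.50 |

| run | time / s | D / % | E / % |
|---|---|---|---|
| birch | 10.0 | 5 | 17 |
| birch | 15.0 | 10 | 23 |
| birch | 20.0 | 17 | 24 |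
| oak | 10.0 | 4 | 16 |
| oak | 15.0 | 16 | 17 |
| oak | 25.0 | 28 | 13 |
| oak | 40.0 | 46 | 15 |
| oak | 60.0 | 46 | 9 |
| oak | 80.0 | 38 | 6 |

(scatter of a reading: 1.5 percentage points)

- time, not beyond 2.0 min, at which the flask holds most D
- the amount of D, in percent of the E charged, at that time

- every charge counts on the volume at the start, and the solution that is fed holds the whole dose
- in the second phase: J; everything else is in the first
- charges count per volume of the first phase; a concentration in a rate is the amount of a species over the volume of its own phase; every rate counts per litre of the first phase
- the earlier runs hold the two phases in the same ratio of volumes as the flask asked about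
- a reading or a percentage of D counts all its forms, free or not
- percentages count the whole charge, also what has not yet gone in
- a reading of E is of its free form alone

I take E to turn into D and D to be lost onward, so D stands flat where its gain equals its loss. Oak does that between 40.0 s and 60.0 s, and there the crossing ratio, free E over D with all forms of D counted, taken at the flat top of D, reads about 0.261, from readings good to 1.5 percentage points. My working rule, read at oak's charge and a guide rather than a constant at another charge, is that D climbs while E over D stands above this ratio and sinks once it stands below.

The charge lies in three heaps: E, D, and what neither reading shows. With E at the ratio times D, the top of D is one over the sum of one, the ratio and the missing share, counted per unit of D. One way borrows oak's missing share at its top, 0.913, and gives 46.0 %. The other takes birch's own share at 20.0 s, counted against what has been fed, 0.529, and gives 55.9 %.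

They part, and each cheats. Oak is read at 0.50 M, and at 10.0 s it lacks 5 points against birch's 3 points, while birch is read mid-feed, and oak's own share was still 0.768 at 25.0 s. So I go round once more, raising birch's share by oak's growth to 0.630, which puts the top of birch at 52.9 %. I place that top close to 60.0 s, since birch's E over D is still 1.41 at 20.0 s.

The forecast says 46 % at 1.1 min, adding “so this estimate is uncertain”. The flask gives 52.7 % at 0.984 min.

    E + D ⇌ G, settled at all times (K = 7.70 /M)
    L + D → Z (k = 0.111 /M/s)
    E + L → D (k = 0.343 /M/s)
    L ⇌ J, rate k4*([L] - [J]/K4) per volume of the first phase (partition coefficient = 0.440, kL = 0.0112 /s)

At that best time the birch flask holds E over D, with G counted in D, of 0.261, beside the ratio of 0.261. The top stands where it does through the path from L + D to Z: the same run without that path reaches 94.6 % instead of 52.7 %. In the neighbour flask charged with 0.063 M, E over D at 2.00 min is still 0.318, so the rule has D climbing up to the end. The computed flask agrees: its best is 57.0 %, and it ends at 57.0 %.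

The readings are simulated on assumed constants.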